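An easy step comes first: D meets E and gives X and G. G, L and Q then each take a further E in the same way.

D 0.80 M (in portions, 4); E 0.600 equiv; time 15 min; the portions of D follow each other after 8.0 s, the first at the start

    D + E ⇌ X + G (K1 = 0.36, k1 = 0.25 M⁻¹ s⁻¹)
    G + E ⇌ X + L (K2 = 1.2, k2 = 0.64 M⁻¹ s⁻¹)
    L + E ⇌ X + Q (K3 = 0.58, k3 = 0.33 M⁻¹ s⁻¹)
    Q + E ⇌ X + Z (K4 = 14, k4 = 0.31 M⁻¹ s⁻¹)

* why nothing more happens at 15 min, or that something still does (all of D has reacted / forward and back rates have come level / it is still moving / E has run out first)
* conversion of D at 15 min
* amount of G at 15 min, in percent of the D charged
* amount of Z at 15 min, in percent of the D charged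

- the reaction counts as stopped when no species that holds the D changes by six tenths of a point or more over the second half of the time
- run time (flask): 15 min

Take the first step at one moment. Its forward rate carries [D][E] and its back rate carries [X][G], so the two are level when [G]/[D] = 0.36 × [E]/[X]. The next steps give [L]/[G], [Q]/[L] and [Z]/[Q] in the same way, with 1.2, 0.58 and 14 times the same ratio. So we watch two amounts, [E] and [X]. Every turnover removes an E and adds an X, so their ratio falls until the back rates catch up.

The portions are in after 24.0 s. The half-life of D by the forward first step alone, at charged concentrations, is 0.096 min, short against 15 min. We therefore expect level rates at the end.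

Our trial value, a plain guess to be tested below, is the charged equivalents of E over one plus those equivalents: 0.375. We name [E]/[X] at level rates the exchange ratio. With it, D and its products, counted per D remaining, sum to 1.28. Each D charged has then made 0.449 equiv of X. Adding the free E asks for 0.617 equiv against 0.600 equiv charged, and we accept that. We reckon conversion 21.8%, G 10.6% and Z 5.43%.

The forecast says forward and back rates have come level, with conversion 21.4% (20.5% to 22.5%), G 10.5% (9.8% to 11.2%) and Z 5.2% (4.7% to 5.8%). Its ground is that “the mixture then settles to the equilibrium of the chain”. Its figures differ a little from ours.

The simulation gives forward and back rates have come level, with conversion 21.4%, G 10.5% and Z 5.22%.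

This is thermodynamic control: the flask ends at [E]/[X] = 0.371, with 27% of its E still free. The reverse step X + G to D + E holds conversion down: the run without it reaches 60.0% instead of 21.4%, a larger effect than that of the falling E. In the neighbour flask with 0.240 equiv of E, the ratio reads 0.254. That predicts [G]/[D] = 0.0915, and the neighbour's amounts give 0.0915.

Its constants belong to no real substance; the rest is arithmetic.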